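The numbers of this flask stand for no real mixture; the result is computed.

Late in a run this flask stops moving. Starting material, target and isomer of the product stand in a closed loop, and what the protic impurity has quenched has left that loop. The next run hangs on what this resting state holds, so I must decide whether heating is worth it.

- cedar: starting material 0.50 M; protic impurity 0.0500 M; free catalyst 0.65 mM; temperature 50 °C; time 2.5 min
- ash: starting material 0.50 M; protic impurity 0.0500 M; free catalyst 0.65 mM; temperature 25 °C; time 2.5 min

- the flask with the highest amount of target, in percent of the starting material charged ("all alike" if they lie within 1.5 percentage points) (cedar / ash / all alike)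
- final target, as a percentage of the starting material charged, in cedar
- final target, as a percentage of the starting material charged, in ash

- constants are those at 25 °C; use the activation energies and enthalpies for any other temperature

    starting material + free catalyst ⇌ target + free catalyst, rate k1*[starting material]*[free catalyst] forward; the back reaction follows from the equilibrium constant (K1 = 0.45, k1 = 4.1 M⁻¹ s⁻¹, Ea1 = 58.0 kJ mol⁻¹, ΔH1 = −15.0 kJ mol⁻¹)
    target ⇌ isomer of the product (K2 = 2.4, k2 = 3.8 × 10⁻⁴ s⁻¹, Ea2 = 88.0 kJ mol⁻¹, ΔH2 = −18.0 kJ mol⁻¹)
    isomer of the product ⇌ starting material (k3 = 0.0031 s⁻¹, Ea3 = 75.0 kJ mol⁻¹)
    starting material + free catalyst → spent catalyst (k4 = 0.0030 M⁻¹ s⁻¹, Ea4 = 73.0 kJ mol⁻¹)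
    starting material + protic impurity → quenched substrate (k5 = 0.053 M⁻¹ s⁻¹, Ea5 = 54.0 kJ mol⁻¹)
    (constants at 25 °C)

For each unit of starting material at rest there stand K of target and K·K′ of isomer, with K and K′ the constants of the first two steps at the flask's temperature. Target's share of the loop is therefore K/(1+K+K·K′). My first round takes that share of what the impurity leaves, which is 90.0 % of the charge when each impurity takes one starting material. With 0.282 and 1.37, cedar comes to 15.2 %, and this number, loop share times what the impurity leaves, is the resting yield. Ash, with 0.45 and 2.4, comes to 16.0 %.

Cedar should get there: target arrives through the catalysed step and the loop closes through the third step, and with the catalyst as charged these relax with half-lives of 0.156 min and 0.259 min, both shorter than the run of 2.5 min. Ash is less sure. Its closing step has a half-life of 1.79 min and its catalysed step 1.35 min, so I put the first answer back and go round once more. Taking the resting target out of the loop, ash's starting material falls from 74.0 % towards 35.6 % and by my estimate stands near 50.2 % at the end. Target, chasing 0.45 times that, has covered 72.4 % of the way, which gives 16.4 %. The gap of 1.1 percentage points to cedar is smaller than the margin of 1.5 points, so I expect a tie and leave the next run at 25 °C.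

The forecast says all alike, with 15.1 % for cedar and 15.6 % for ash, the colder flask coming from “a rough mental integration”. My ash figure is higher.

The simulation gives 15.2 % in cedar, level with the resting yield of 15.2 %, and 15.9 % in ash, so the verdict is all alike. Ash's target has moved by 5 points at a catalyst charge of 0.345 mM or a time of 1.07 min.

Take cedar's neighbour, charged with 0.12 M of starting material, its other charges, temperature and time as in cedar. The loop share stays 16.9 %, but the impurity now stands at 0.417 equiv, so the first round gives 9.86 %. Going round again, 9.5 % of the impurity is still there at 2.50 min and quenched substrate is 37.7 %, which gives 10.5 %. That flask holds 10.6 % of target.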